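**Retrosynthetic overview**
1. Target ⇐ octabenzyl ether 34 ⇐ Mizoroki–Heck union of bis(dihydrobenzofuran) bromide 31 with styrene 33 (ring E), then global debenzylation.
2. Each trans-2,3-diaryl-dihydrobenzofuran ⇐ acid-mediated C2–O closure of a 1,2,2-triarylethanol, where the fixed diarylmethine C3 directs C2 ⇐ Baeyer–Villiger excision of a methyl ketone ⇐ 3,4-diaryl-chroman-2-one.
3. Key C–C bond (C2–C3 of each dihydrobenzofuran) ⇐ catalytic asymmetric enamine Michael addition of arylacetaldehyde 6 to an o-quinone methide released from sulfone 10 or 22; both sulfones come from the common aldehyde 4.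
4. Ring order: first chromanone (13) → inner furan (19); the aryl bromide of 19 becomes the nucleophile for the second carbinol → second chromanone (25) → outer furan (31) → stilbene.

Assumption: quinone methides 11 and 23 react as their E isomers with the same topicity the (S)-prolinol catalyst shows toward nitroalkenes; if lactone 13 proves antipodal, the (R)-catalyst is used with nothing else changed.

Abbreviations: Bn = benzyl; TBS = tert-butyldimethylsilyl; Q = (2S,3S)-4-(benzyloxy)-2-[4-(benzyloxy)phenyl]-3-[3,5-bis(benzyloxy)phenyl]-2,3-dihydro-1-benzofuran-6-yl (compound 19 with Br replaced by the bond).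

**Route**

Step 1
Reactants: 1 4-bromo-2,6-difluorobenzaldehyde
Product: 2 2-(benzyloxy)-4-bromo-6-fluorobenzaldehyde
Conditions: BnOH (1.0 eq), K2CO3, DMF, 50 °C
Reagents that add atoms: benzyl alcohol OCc1ccccc1
Why: SNAr at one formyl-activated ortho-fluorine; the first alkoxy group deactivates the ring, so one equivalent of alcohol stops at the mono-ether.

Step 2
Reactants: 2 2-(benzyloxy)-4-bromo-6-fluorobenzaldehyde
Product: 4 2-(benzyloxy)-4-bromo-6-hydroxybenzaldehyde, via sulfonylethyl ether 3 (not isolated)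
Conditions: MeSO2CH2CH2OH, NaH, DMF, 0 °C → rt; then aq HCl
Reagents that add atoms: 2-(methylsulfonyl)ethanol CS(=O)(=O)CCO
Why: A second SNAr with a hydroxide surrogate, then E1cB loss of methyl vinyl sulfone from 3, unmasks the phenol without touching aldehyde or bromide.

Step 3
Reactants: 5 2-[4-(benzyloxy)phenyl]ethan-1-ol
Product: 6 [4-(benzyloxy)phenyl]acetaldehyde
Conditions: Dess–Martin periodinane, CH2Cl2, 0 °C → rt; used at once
Reagents that add atoms: none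
Why: Dess–Martin oxidation stops at the enolisable arylacetaldehyde under neutral conditions.

Step 4
Reactants: 7 1,3-bis(benzyloxy)-5-bromobenzene; 4 2-(benzyloxy)-4-bromo-6-hydroxybenzaldehyde
Product: 9 [2-(benzyloxy)-4-bromo-6-hydroxyphenyl][3,5-bis(benzyloxy)phenyl]methanol (racemic), via Grignard reagent 8 (not isolated)
Conditions: 7 (2.3 eq), Mg, THF, rt; then 4, 0 °C → rt; H2O quench; crude product used directly
Reagents that add atoms: none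
Why: Grignard addition to the aldehyde after the first equivalent deprotonates the phenol; the racemic carbinol centre is erased in step 6.

Step 5
Reactants: 9 [2-(benzyloxy)-4-bromo-6-hydroxyphenyl][3,5-bis(benzyloxy)phenyl]methanol
Product: 10 3-(benzyloxy)-5-bromo-2-{[3,5-bis(benzyloxy)phenyl](4-methylbenzenesulfonyl)methyl}phenol (racemic)
Conditions: p-TolSO2H, CH2Cl2, rt
Reagents that add atoms: p-toluenesulfinic acid Cc1ccc(cc1)S(O)=O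
Why: SN1 substitution of the electron-rich o-hydroxybenzhydrol by sulfinate gives a bench-stable quinone methide precursor.

Step 6
Reactants: 10 3-(benzyloxy)-5-bromo-2-{[3,5-bis(benzyloxy)phenyl](4-methylbenzenesulfonyl)methyl}phenol; 6 [4-(benzyloxy)phenyl]acetaldehyde
Product: 13 (3S,4S)-5-(benzyloxy)-7-bromo-3-[4-(benzyloxy)phenyl]-4-[3,5-bis(benzyloxy)phenyl]chroman-2-one, via quinone methide 11 (not isolated), via lactol 12 (not isolated)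
Conditions: 6 (2.5 eq), (S)-α,α-diphenylprolinol trimethylsilyl ether (20 mol%), K2CO3, CH2Cl2, 0 °C → rt; filter; then Dess–Martin periodinane, rt
Reagents that add atoms: none
Why: Base eliminates sulfinate to give 11, and the E-enamine of 6 attacks it through its unshielded Si face in an intermolecular enamine Michael addition that forms the C3–C4 bond (the later furan C2–C3 bond) and sets C4 as S and C3 as S (trans), followed by hemiacetal closure to 12 and lactol oxidation; C3 is epimerisable and not needed later.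

Step 7
Reactants: 13 (3S,4S)-5-(benzyloxy)-7-bromo-3-[4-(benzyloxy)phenyl]-4-[3,5-bis(benzyloxy)phenyl]chroman-2-one
Product: 14 (2S,3S)-3-[2-(benzyloxy)-4-bromo-6-hydroxyphenyl]-2-[4-(benzyloxy)phenyl]-3-[3,5-bis(benzyloxy)phenyl]-N-methoxy-N-methylpropanamide
Conditions: Me(MeO)NH·HCl, iPrMgCl, THF, −20 → 0 °C
Reagents that add atoms: N,O-dimethylhydroxylamine hydrochloride CNOC.Cl
Why: Magnesium-amide aminolysis of the aryl lactone (Weinreb amide formation) frees the phenol that becomes the furan oxygen; the non-acidic diarylmethine centre is untouched.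

Step 8
Reactants: 14 (2S,3S)-3-[2-(benzyloxy)-4-bromo-6-hydroxyphenyl]-2-[4-(benzyloxy)phenyl]-3-[3,5-bis(benzyloxy)phenyl]-N-methoxy-N-methylpropanamide
Product: 15 (2S,3S)-3-{2-(benzyloxy)-4-bromo-6-[(tert-butyldimethylsilyl)oxy]phenyl}-2-[4-(benzyloxy)phenyl]-3-[3,5-bis(benzyloxy)phenyl]-N-methoxy-N-methylpropanamide
Conditions: TBSCl, imidazole, DMF, rt
Reagents that add atoms: tert-butyldimethylsilyl chloride CC(C)(C)[Si](C)(C)Cl
Why: Phenol silylation blocks re-lactonisation and hemiketal formation in the next two steps.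

Step 9
Reactants: 15 (2S,3S)-3-{2-(benzyloxy)-4-bromo-6-[(tert-butyldimethylsilyl)oxy]phenyl}-2-[4-(benzyloxy)phenyl]-3-[3,5-bis(benzyloxy)phenyl]-N-methoxy-N-methylpropanamide
Product: 16 (3S,4S)-4-{2-(benzyloxy)-4-bromo-6-[(tert-butyldimethylsilyl)oxy]phenyl}-3-[4-(benzyloxy)phenyl]-4-[3,5-bis(benzyloxy)phenyl]butan-2-one
Conditions: MeMgBr, THF, 0 °C
Reagents that add atoms: methylmagnesium bromide C[Mg]Br
Why: Weinreb ketone synthesis; the chelated tetrahedral intermediate stops at the methyl ketone.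

Step 10
Reactants: 16 (3S,4S)-4-{2-(benzyloxy)-4-bromo-6-[(tert-butyldimethylsilyl)oxy]phenyl}-3-[4-(benzyloxy)phenyl]-4-[3,5-bis(benzyloxy)phenyl]butan-2-one
Product: 17 (1S,2S)-2-{2-(benzyloxy)-4-bromo-6-[(tert-butyldimethylsilyl)oxy]phenyl}-1-[4-(benzyloxy)phenyl]-2-[3,5-bis(benzyloxy)phenyl]ethyl acetate
Conditions: mCPBA, CH2Cl2, 0 °C → rt
Reagents that add atoms: 3-chloroperoxybenzoic acid OOC(=O)c1cccc(Cl)c1
Why: Baeyer–Villiger oxidation; the secondary p-alkoxybenzylic carbon migrates in preference to methyl with retention, replacing the acyl carbon by oxygen.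

Step 11
Reactants: 17 (1S,2S)-2-{2-(benzyloxy)-4-bromo-6-[(tert-butyldimethylsilyl)oxy]phenyl}-1-[4-(benzyloxy)phenyl]-2-[3,5-bis(benzyloxy)phenyl]ethyl acetate
Product: 18 (1S,2S)-2-[2-(benzyloxy)-4-bromo-6-hydroxyphenyl]-1-[4-(benzyloxy)phenyl]-2-[3,5-bis(benzyloxy)phenyl]ethan-1-ol
Conditions: K2CO3 (cat.), MeOH/THF, 40 °C
Reagents that add atoms: none
Why: Base-catalysed methanolysis (transesterification) removes the acetate and the aryl silyl ether together.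

Step 12
Reactants: 18 (1S,2S)-2-[2-(benzyloxy)-4-bromo-6-hydroxyphenyl]-1-[4-(benzyloxy)phenyl]-2-[3,5-bis(benzyloxy)phenyl]ethan-1-ol
Product: 19 (2S,3S)-4-(benzyloxy)-2-[4-(benzyloxy)phenyl]-3-[3,5-bis(benzyloxy)phenyl]-6-bromo-2,3-dihydro-1-benzofuran
Conditions: TsOH·H2O (10 mol%), 4 Å MS, CH2Cl2, rt
Reagents that add atoms: none
Why: SN1 cycloetherification: the p-benzyloxybenzylic cation is trapped reversibly by the phenol, and the fixed (S) diarylmethine C3 places the C2 aryl trans, setting C2 as S under thermodynamic control.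

Step 13
Reactants: 19 (2S,3S)-4-(benzyloxy)-2-[4-(benzyloxy)phenyl]-3-[3,5-bis(benzyloxy)phenyl]-6-bromo-2,3-dihydro-1-benzofuran; 4 2-(benzyloxy)-4-bromo-6-hydroxybenzaldehyde
Product: 21 [2-(benzyloxy)-4-bromo-6-hydroxyphenyl](Q)methanol (both carbinol epimers), via aryllithium 20 (not isolated)
Conditions: 19, n-BuLi, THF, −78 °C; then sodium phenoxide of 4 (4, NaH, THF, 0 °C), −78 → 0 °C; H2O quench; crude product used directly
Reagents that add atoms: none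
Why: Bromine–lithium exchange then 1,2-addition of the aryllithium to the aldehyde; the carbinol centre is erased in step 15.

Step 14
Reactants: 21 [2-(benzyloxy)-4-bromo-6-hydroxyphenyl](Q)methanol
Product: 22 3-(benzyloxy)-5-bromo-2-[Q(4-methylbenzenesulfonyl)methyl]phenol (both epimers)
Conditions: p-TolSO2H, CH2Cl2, rt
Reagents that add atoms: p-toluenesulfinic acid Cc1ccc(cc1)S(O)=O
Why: SN1 sulfinate substitution as in step 5; any reversible opening of the existing furan returns the trans isomer because its C3 is fixed.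

Step 15
Reactants: 22 3-(benzyloxy)-5-bromo-2-[Q(4-methylbenzenesulfonyl)methyl]phenol; 6 [4-(benzyloxy)phenyl]acetaldehyde
Product: 25 (3S,4S)-5-(benzyloxy)-7-bromo-3-[4-(benzyloxy)phenyl]-4-Q-chroman-2-one, via quinone methide 23 (not isolated), via lactol 24 (not isolated)
Conditions: 6 (2.5 eq), (S)-α,α-diphenylprolinol trimethylsilyl ether (20 mol%), K2CO3, CH2Cl2, 0 °C → rt; filter; then Dess–Martin periodinane, rt
Reagents that add atoms: none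
Why: The same enamine Michael addition, hemiacetal closure and lactol oxidation; catalyst control overrides the remote centres of Q and sets C4 as S (C3 S, trans).

Step 16
Reactants: 25 (3S,4S)-5-(benzyloxy)-7-bromo-3-[4-(benzyloxy)phenyl]-4-Q-chroman-2-one
Product: 26 (2S,3S)-3-[2-(benzyloxy)-4-bromo-6-hydroxyphenyl]-2-[4-(benzyloxy)phenyl]-N-methoxy-N-methyl-3-Q-propanamide
Conditions: Me(MeO)NH·HCl, iPrMgCl, THF, −20 → 0 °C
Reagents that add atoms: N,O-dimethylhydroxylamine hydrochloride CNOC.Cl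
Why: Weinreb amide formation by magnesium-amide lactone opening; these conditions are not Lewis acidic enough to open the existing furan.

Step 17
Reactants: 26 (2S,3S)-3-[2-(benzyloxy)-4-bromo-6-hydroxyphenyl]-2-[4-(benzyloxy)phenyl]-N-methoxy-N-methyl-3-Q-propanamide
Product: 27 (2S,3S)-3-{2-(benzyloxy)-4-bromo-6-[(tert-butyldimethylsilyl)oxy]phenyl}-2-[4-(benzyloxy)phenyl]-N-methoxy-N-methyl-3-Q-propanamide
Conditions: TBSCl, imidazole, DMF, rt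
Reagents that add atoms: tert-butyldimethylsilyl chloride CC(C)(C)[Si](C)(C)Cl
Why: Phenol silylation as in step 8.

Step 18
Reactants: 27 (2S,3S)-3-{2-(benzyloxy)-4-bromo-6-[(tert-butyldimethylsilyl)oxy]phenyl}-2-[4-(benzyloxy)phenyl]-N-methoxy-N-methyl-3-Q-propanamide
Product: 28 (3S,4S)-4-{2-(benzyloxy)-4-bromo-6-[(tert-butyldimethylsilyl)oxy]phenyl}-3-[4-(benzyloxy)phenyl]-4-Q-butan-2-one
Conditions: MeMgBr, THF, 0 °C
Reagents that add atoms: methylmagnesium bromide C[Mg]Br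
Why: Weinreb ketone synthesis as in step 9.

Step 19
Reactants: 28 (3S,4S)-4-{2-(benzyloxy)-4-bromo-6-[(tert-butyldimethylsilyl)oxy]phenyl}-3-[4-(benzyloxy)phenyl]-4-Q-butan-2-one
Product: 29 (1S,2S)-2-{2-(benzyloxy)-4-bromo-6-[(tert-butyldimethylsilyl)oxy]phenyl}-1-[4-(benzyloxy)phenyl]-2-Q-ethyl acetate
Conditions: mCPBA, CH2Cl2, 0 °C → rt
Reagents that add atoms: 3-chloroperoxybenzoic acid OOC(=O)c1cccc(Cl)c1
Why: Baeyer–Villiger oxidation with retentive migration of the p-alkoxybenzylic carbon; no alkene is present yet.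

Step 20
Reactants: 29 (1S,2S)-2-{2-(benzyloxy)-4-bromo-6-[(tert-butyldimethylsilyl)oxy]phenyl}-1-[4-(benzyloxy)phenyl]-2-Q-ethyl acetate
Product: 30 (1S,2S)-2-[2-(benzyloxy)-4-bromo-6-hydroxyphenyl]-1-[4-(benzyloxy)phenyl]-2-Q-ethan-1-ol
Conditions: K2CO3 (cat.), MeOH/THF, 40 °C
Reagents that add atoms: none
Why: Methanolysis of acetate and aryl silyl ether as in step 11.

Step 21
Reactants: 30 (1S,2S)-2-[2-(benzyloxy)-4-bromo-6-hydroxyphenyl]-1-[4-(benzyloxy)phenyl]-2-Q-ethan-1-ol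
Product: 31 (2S,3S)-4-(benzyloxy)-2-[4-(benzyloxy)phenyl]-6-bromo-3-Q-2,3-dihydro-1-benzofuran
Conditions: TsOH·H2O (10 mol%), 4 Å MS, CH2Cl2, rt
Reagents that add atoms: none
Why: SN1 cycloetherification as in step 12; the (S) diarylmethine carbon sets the new C2 as S (trans), and the first furan re-closes trans if it opens.

Step 22
Reactants: 32 2,4-bis(benzyloxy)benzaldehyde
Product: 33 2,4-bis(benzyloxy)-1-ethenylbenzene
Conditions: Ph3PCH3Br, KOtBu, THF, 0 °C → rt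
Reagents that add atoms: methyltriphenylphosphonium bromide C[P+](c1ccccc1)(c1ccccc1)c1ccccc1.[Br-]
Why: Wittig methylenation of a non-enolisable aldehyde.

Step 23
Reactants: 31 (2S,3S)-4-(benzyloxy)-2-[4-(benzyloxy)phenyl]-6-bromo-3-Q-2,3-dihydro-1-benzofuran; 33 2,4-bis(benzyloxy)-1-ethenylbenzene
Product: 34 (2S,3S)-4-(benzyloxy)-2-[4-(benzyloxy)phenyl]-6-{(E)-2-[2,4-bis(benzyloxy)phenyl]ethenyl}-3-Q-2,3-dihydro-1-benzofuran
Conditions: Pd(OAc)2 (5 mol%), P(o-tol)3 (15 mol%), Et3N, DMF, 100 °C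
Reagents that add atoms: none
Why: Mizoroki–Heck reaction of an unhindered aryl bromide; syn insertion at the terminal carbon and syn β-hydride elimination give the E-stilbene.

Step 24
Reactants: 34 (2S,3S)-4-(benzyloxy)-2-[4-(benzyloxy)phenyl]-6-{(E)-2-[2,4-bis(benzyloxy)phenyl]ethenyl}-3-Q-2,3-dihydro-1-benzofuran
Product: 35 4-[(E)-2-{(2S,3S)-3-[(2S,3S)-3-(3,5-dihydroxyphenyl)-4-hydroxy-2-(4-hydroxyphenyl)-2,3-dihydro-1-benzofuran-6-yl]-4-hydroxy-2-(4-hydroxyphenyl)-2,3-dihydro-1-benzofuran-6-yl}ethenyl]benzene-1,3-diol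
Conditions: BCl3, pentamethylbenzene, CH2Cl2, −78 °C; then H2O
Reagents that add atoms: none
Why: Lewis-acid debenzylation with a non-Lewis-basic cation scavenger cleaves all eight benzyl ethers at low temperature without reducing the stilbene or epimerising the trans furans.

**Compound list**
1 | 4-bromo-2,6-difluorobenzaldehyde | O=Cc1c(F)cc(Br)cc1F | starting material
2 | 2-(benzyloxy)-4-bromo-6-fluorobenzaldehyde | O=Cc1c(F)cc(Br)cc1OCc1ccccc1 | intermediate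
3 | 2-(benzyloxy)-4-bromo-6-[2-(methylsulfonyl)ethoxy]benzaldehyde | O=Cc1c(OCCS(C)(=O)=O)cc(Br)cc1OCc1ccccc1 | intermediate
4 | 2-(benzyloxy)-4-bromo-6-hydroxybenzaldehyde | O=Cc1c(O)cc(Br)cc1OCc1ccccc1 | intermediate
5 | 2-[4-(benzyloxy)phenyl]ethan-1-ol | OCCc1ccc(OCc2ccccc2)cc1 | starting material
6 | [4-(benzyloxy)phenyl]acetaldehyde | O=CCc1ccc(OCc2ccccc2)cc1 | intermediate
7 | 1,3-bis(benzyloxy)-5-bromobenzene | Brc1cc(OCc2ccccc2)cc(OCc2ccccc2)c1 | starting material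
8 | [3,5-bis(benzyloxy)phenyl]magnesium bromide | Br[Mg]c1cc(OCc2ccccc2)cc(OCc2ccccc2)c1 | intermediate
9 | [2-(benzyloxy)-4-bromo-6-hydroxyphenyl][3,5-bis(benzyloxy)phenyl]methanol (racemic) | OC(c1cc(OCc2ccccc2)cc(OCc2ccccc2)c1)c1c(O)cc(Br)cc1OCc1ccccc1 | intermediate
10 | 3-(benzyloxy)-5-bromo-2-{[3,5-bis(benzyloxy)phenyl](4-methylbenzenesulfonyl)methyl}phenol (racemic) | Cc1ccc(cc1)S(=O)(=O)C(c1cc(OCc2ccccc2)cc(OCc2ccccc2)c1)c1c(O)cc(Br)cc1OCc1ccccc1 | intermediate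
11 | (6E)-5-(benzyloxy)-3-bromo-6-{[3,5-bis(benzyloxy)phenyl]methylidene}cyclohexa-2,4-dien-1-one | O=C1C=C(Br)C=C(OCc2ccccc2)/C1=C\c1cc(OCc2ccccc2)cc(OCc2ccccc2)c1 | intermediate
12 | (3S,4S)-5-(benzyloxy)-7-bromo-3-[4-(benzyloxy)phenyl]-4-[3,5-bis(benzyloxy)phenyl]chroman-2-ol (both C2 anomers) | OC1Oc2cc(Br)cc(OCc3ccccc3)c2[C@H](c2cc(OCc3ccccc3)cc(OCc3ccccc3)c2)[C@H]1c1ccc(OCc2ccccc2)cc1 | intermediate
13 | (3S,4S)-5-(benzyloxy)-7-bromo-3-[4-(benzyloxy)phenyl]-4-[3,5-bis(benzyloxy)phenyl]chroman-2-one | O=C1Oc2cc(Br)cc(OCc3ccccc3)c2[C@H](c2cc(OCc3ccccc3)cc(OCc3ccccc3)c2)[C@H]1c1ccc(OCc2ccccc2)cc1 | intermediate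
14 | (2S,3S)-3-[2-(benzyloxy)-4-bromo-6-hydroxyphenyl]-2-[4-(benzyloxy)phenyl]-3-[3,5-bis(benzyloxy)phenyl]-N-methoxy-N-methylpropanamide | CON(C)C(=O)[C@H](c1ccc(OCc2ccccc2)cc1)[C@@H](c1cc(OCc2ccccc2)cc(OCc2ccccc2)c1)c1c(O)cc(Br)cc1OCc1ccccc1 | intermediate
15 | (2S,3S)-3-{2-(benzyloxy)-4-bromo-6-[(tert-butyldimethylsilyl)oxy]phenyl}-2-[4-(benzyloxy)phenyl]-3-[3,5-bis(benzyloxy)phenyl]-N-methoxy-N-methylpropanamide | CON(C)C(=O)[C@H](c1ccc(OCc2ccccc2)cc1)[C@@H](c1cc(OCc2ccccc2)cc(OCc2ccccc2)c1)c1c(O[Si](C)(C)C(C)(C)C)cc(Br)cc1OCc1ccccc1 | intermediate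
16 | (3S,4S)-4-{2-(benzyloxy)-4-bromo-6-[(tert-butyldimethylsilyl)oxy]phenyl}-3-[4-(benzyloxy)phenyl]-4-[3,5-bis(benzyloxy)phenyl]butan-2-one | CC(=O)[C@H](c1ccc(OCc2ccccc2)cc1)[C@@H](c1cc(OCc2ccccc2)cc(OCc2ccccc2)c1)c1c(O[Si](C)(C)C(C)(C)C)cc(Br)cc1OCc1ccccc1 | intermediate
17 | (1S,2S)-2-{2-(benzyloxy)-4-bromo-6-[(tert-butyldimethylsilyl)oxy]phenyl}-1-[4-(benzyloxy)phenyl]-2-[3,5-bis(benzyloxy)phenyl]ethyl acetate | CC(=O)O[C@H](c1ccc(OCc2ccccc2)cc1)[C@@H](c1cc(OCc2ccccc2)cc(OCc2ccccc2)c1)c1c(O[Si](C)(C)C(C)(C)C)cc(Br)cc1OCc1ccccc1 | intermediate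
18 | (1S,2S)-2-[2-(benzyloxy)-4-bromo-6-hydroxyphenyl]-1-[4-(benzyloxy)phenyl]-2-[3,5-bis(benzyloxy)phenyl]ethan-1-ol | O[C@H](c1ccc(OCc2ccccc2)cc1)[C@@H](c1cc(OCc2ccccc2)cc(OCc2ccccc2)c1)c1c(O)cc(Br)cc1OCc1ccccc1 | intermediate
19 | (2S,3S)-4-(benzyloxy)-2-[4-(benzyloxy)phenyl]-3-[3,5-bis(benzyloxy)phenyl]-6-bromo-2,3-dihydro-1-benzofuran | Brc1cc(OCc2ccccc2)c2c(c1)O[C@H](c1ccc(OCc3ccccc3)cc1)[C@H]2c1cc(OCc2ccccc2)cc(OCc2ccccc2)c1 | intermediate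
20 | Q-lithium (6-lithio analogue of 19) | [Li]c1cc(OCc2ccccc2)c2c(c1)O[C@H](c1ccc(OCc3ccccc3)cc1)[C@H]2c1cc(OCc2ccccc2)cc(OCc2ccccc2)c1 | intermediate
21 | [2-(benzyloxy)-4-bromo-6-hydroxyphenyl](Q)methanol (both carbinol epimers) | OC(c1cc(OCc2ccccc2)c2c(c1)O[C@H](c1ccc(OCc3ccccc3)cc1)[C@H]2c1cc(OCc2ccccc2)cc(OCc2ccccc2)c1)c1c(O)cc(Br)cc1OCc1ccccc1 | intermediate
22 | 3-(benzyloxy)-5-bromo-2-[Q(4-methylbenzenesulfonyl)methyl]phenol (both epimers) | Cc1ccc(cc1)S(=O)(=O)C(c1cc(OCc2ccccc2)c2c(c1)O[C@H](c1ccc(OCc3ccccc3)cc1)[C@H]2c1cc(OCc2ccccc2)cc(OCc2ccccc2)c1)c1c(O)cc(Br)cc1OCc1ccccc1 | intermediate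
23 | (6E)-5-(benzyloxy)-3-bromo-6-(Q-methylidene)cyclohexa-2,4-dien-1-one | O=C1C=C(Br)C=C(OCc2ccccc2)/C1=C\c1cc(OCc2ccccc2)c2c(c1)O[C@H](c1ccc(OCc3ccccc3)cc1)[C@H]2c1cc(OCc2ccccc2)cc(OCc2ccccc2)c1 | intermediate
24 | (3S,4S)-5-(benzyloxy)-7-bromo-3-[4-(benzyloxy)phenyl]-4-Q-chroman-2-ol (both C2 anomers) | OC1Oc2cc(Br)cc(OCc3ccccc3)c2[C@H](c3cc(OCc4ccccc4)c4c(c3)O[C@H](c3ccc(OCc5ccccc5)cc3)[C@H]4c3cc(OCc4ccccc4)cc(OCc4ccccc4)c3)[C@H]1c1ccc(OCc2ccccc2)cc1 | intermediate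
25 | (3S,4S)-5-(benzyloxy)-7-bromo-3-[4-(benzyloxy)phenyl]-4-Q-chroman-2-one | O=C1Oc2cc(Br)cc(OCc3ccccc3)c2[C@H](c3cc(OCc4ccccc4)c4c(c3)O[C@H](c3ccc(OCc5ccccc5)cc3)[C@H]4c3cc(OCc4ccccc4)cc(OCc4ccccc4)c3)[C@H]1c1ccc(OCc2ccccc2)cc1 | intermediate
26 | (2S,3S)-3-[2-(benzyloxy)-4-bromo-6-hydroxyphenyl]-2-[4-(benzyloxy)phenyl]-N-methoxy-N-methyl-3-Q-propanamide | CON(C)C(=O)[C@H](c1ccc(OCc2ccccc2)cc1)[C@@H](c1cc(OCc2ccccc2)c2c(c1)O[C@H](c1ccc(OCc3ccccc3)cc1)[C@H]2c1cc(OCc2ccccc2)cc(OCc2ccccc2)c1)c1c(O)cc(Br)cc1OCc1ccccc1 | intermediate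
27 | (2S,3S)-3-{2-(benzyloxy)-4-bromo-6-[(tert-butyldimethylsilyl)oxy]phenyl}-2-[4-(benzyloxy)phenyl]-N-methoxy-N-methyl-3-Q-propanamide | CON(C)C(=O)[C@H](c1ccc(OCc2ccccc2)cc1)[C@@H](c1cc(OCc2ccccc2)c2c(c1)O[C@H](c1ccc(OCc3ccccc3)cc1)[C@H]2c1cc(OCc2ccccc2)cc(OCc2ccccc2)c1)c1c(O[Si](C)(C)C(C)(C)C)cc(Br)cc1OCc1ccccc1 | intermediate
28 | (3S,4S)-4-{2-(benzyloxy)-4-bromo-6-[(tert-butyldimethylsilyl)oxy]phenyl}-3-[4-(benzyloxy)phenyl]-4-Q-butan-2-one | CC(=O)[C@H](c1ccc(OCc2ccccc2)cc1)[C@@H](c1cc(OCc2ccccc2)c2c(c1)O[C@H](c1ccc(OCc3ccccc3)cc1)[C@H]2c1cc(OCc2ccccc2)cc(OCc2ccccc2)c1)c1c(O[Si](C)(C)C(C)(C)C)cc(Br)cc1OCc1ccccc1 | intermediate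
29 | (1S,2S)-2-{2-(benzyloxy)-4-bromo-6-[(tert-butyldimethylsilyl)oxy]phenyl}-1-[4-(benzyloxy)phenyl]-2-Q-ethyl acetate | CC(=O)O[C@H](c1ccc(OCc2ccccc2)cc1)[C@@H](c1cc(OCc2ccccc2)c2c(c1)O[C@H](c1ccc(OCc3ccccc3)cc1)[C@H]2c1cc(OCc2ccccc2)cc(OCc2ccccc2)c1)c1c(O[Si](C)(C)C(C)(C)C)cc(Br)cc1OCc1ccccc1 | intermediate
30 | (1S,2S)-2-[2-(benzyloxy)-4-bromo-6-hydroxyphenyl]-1-[4-(benzyloxy)phenyl]-2-Q-ethan-1-ol | O[C@H](c1ccc(OCc2ccccc2)cc1)[C@@H](c1cc(OCc2ccccc2)c2c(c1)O[C@H](c1ccc(OCc3ccccc3)cc1)[C@H]2c1cc(OCc2ccccc2)cc(OCc2ccccc2)c1)c1c(O)cc(Br)cc1OCc1ccccc1 | intermediate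
31 | (2S,3S)-4-(benzyloxy)-2-[4-(benzyloxy)phenyl]-6-bromo-3-Q-2,3-dihydro-1-benzofuran | Brc1cc(OCc2ccccc2)c2c(c1)O[C@H](c1ccc(OCc3ccccc3)cc1)[C@H]2c1cc(OCc2ccccc2)c2c(c1)O[C@H](c1ccc(OCc3ccccc3)cc1)[C@H]2c1cc(OCc2ccccc2)cc(OCc2ccccc2)c1 | intermediate
32 | 2,4-bis(benzyloxy)benzaldehyde | O=Cc1ccc(OCc2ccccc2)cc1OCc1ccccc1 | starting material
33 | 2,4-bis(benzyloxy)-1-ethenylbenzene | C=Cc1ccc(OCc2ccccc2)cc1OCc1ccccc1 | intermediate
34 | (2S,3S)-4-(benzyloxy)-2-[4-(benzyloxy)phenyl]-6-{(E)-2-[2,4-bis(benzyloxy)phenyl]ethenyl}-3-Q-2,3-dihydro-1-benzofuran (octabenzyl ether of the target) | C(c1ccccc1)Oc1ccc(/C=C/c2cc(OCc3ccccc3)c3c(c2)O[C@H](c2ccc(OCc4ccccc4)cc2)[C@H]3c2cc(OCc3ccccc3)c3c(c2)O[C@H](c2ccc(OCc4ccccc4)cc2)[C@H]3c2cc(OCc3ccccc3)cc(OCc3ccccc3)c2)c(OCc2ccccc2)c1 | intermediate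
35 | 4-[(E)-2-{(2S,3S)-3-[(2S,3S)-3-(3,5-dihydroxyphenyl)-4-hydroxy-2-(4-hydroxyphenyl)-2,3-dihydro-1-benzofuran-6-yl]-4-hydroxy-2-(4-hydroxyphenyl)-2,3-dihydro-1-benzofuran-6-yl}ethenyl]benzene-1,3-diol (CNP0186204.1) | Oc1ccc([C@H]2Oc3cc(/C=C/c4ccc(O)cc4O)cc(O)c3[C@@H]2c2cc(O)c3c(c2)O[C@H](c2ccc(O)cc2)[C@H]3c2cc(O)cc(O)c2)cc1 | target

**Step count**
Total steps: 24. Longest linear sequence: 22 steps (steps 1, 2, 4–21, 23, 24).

**Three steps most likely to fail**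

Step 6 (repeated as step 15): the enantioselective Michael addition to a hindered, 2,6-dioxygenated quinone methide may be slow or poorly selective, and its facial sense rests on analogy.

Step 10 (repeated as step 19): the Baeyer–Villiger oxidation of a crowded α-aryl ketone may be slow, and the peracid may attack the electron-rich rings. The fallback sets out from Weinreb amide 15 and comes back at acetate 17. DIBAL-H (THF, −78 °C) gives (2S,3S)-3-{2-(benzyloxy)-4-bromo-6-[(tert-butyldimethylsilyl)oxy]phenyl}-2-[4-(benzyloxy)phenyl]-3-[3,5-bis(benzyloxy)phenyl]propanal F1. Pinnick oxidation (NaClO2, NaH2PO4, 2-methyl-2-butene) gives the corresponding (2S,3S)-propanoic acid F2. Oxidative decarboxylation with Pb(OAc)4 in AcOH/benzene at 60 °C passes through the p-alkoxybenzylic cation and gives 17 together with its C1 epimer, (1R,2S)-2-{2-(benzyloxy)-4-bromo-6-[(tert-butyldimethylsilyl)oxy]phenyl}-1-[4-(benzyloxy)phenyl]-2-[3,5-bis(benzyloxy)phenyl]ethyl acetate F3. In step 11 the epimer gives (1R,2S)-2-[2-(benzyloxy)-4-bromo-6-hydroxyphenyl]-1-[4-(benzyloxy)phenyl]-2-[3,5-bis(benzyloxy)phenyl]ethan-1-ol F4. Both 18 and F4 close to 19 in step 12, because the carbinol configuration is lost on ionisation.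

Step 24: eight benzyl ethers must be cleaved next to a stilbene, a 2-hydroxystilbene unit and two acid-labile benzylic ethers. The fallback sets out from bromide 31 and comes back at target 35, moving the debenzylation ahead of the stilbene and finishing with a mild base-labile group.
- BCl3/pentamethylbenzene on 31 gives the hexaphenol (2S,3S)-6-bromo-3-[(2S,3S)-3-(3,5-dihydroxyphenyl)-4-hydroxy-2-(4-hydroxyphenyl)-2,3-dihydro-1-benzofuran-6-yl]-2-(4-hydroxyphenyl)-2,3-dihydro-1-benzofuran-4-ol F5.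
- Ac2O/pyridine gives its hexaacetate F6.
- Commercial 2,4-dihydroxybenzaldehyde with excess Ph3P=CH2 gives 4-ethenylbenzene-1,3-diol F7, acetylated in the same flask to 4-ethenyl-1,3-phenylene diacetate F8.
- Mizoroki–Heck coupling of F6 with F8 (Pd(OAc)2, P(o-tol)3, Et3N, DMF, 90 °C) gives the octaacetate of the target F9.
- K2CO3 in MeOH at 0 °C then gives 35.

Further compounds
F1 | step 10 | (2S,3S)-3-{2-(benzyloxy)-4-bromo-6-[(tert-butyldimethylsilyl)oxy]phenyl}-2-[4-(benzyloxy)phenyl]-3-[3,5-bis(benzyloxy)phenyl]propanal | O=C[C@H](c1ccc(OCc2ccccc2)cc1)[C@@H](c1cc(OCc2ccccc2)cc(OCc2ccccc2)c1)c1c(O[Si](C)(C)C(C)(C)C)cc(Br)cc1OCc1ccccc1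
F2 | step 10 | (2S,3S)-3-{2-(benzyloxy)-4-bromo-6-[(tert-butyldimethylsilyl)oxy]phenyl}-2-[4-(benzyloxy)phenyl]-3-[3,5-bis(benzyloxy)phenyl]propanoic acid | OC(=O)[C@H](c1ccc(OCc2ccccc2)cc1)[C@@H](c1cc(OCc2ccccc2)cc(OCc2ccccc2)c1)c1c(O[Si](C)(C)C(C)(C)C)cc(Br)cc1OCc1ccccc1
F3 | step 10 | (1R,2S)-2-{2-(benzyloxy)-4-bromo-6-[(tert-butyldimethylsilyl)oxy]phenyl}-1-[4-(benzyloxy)phenyl]-2-[3,5-bis(benzyloxy)phenyl]ethyl acetate | CC(=O)O[C@@H](c1ccc(OCc2ccccc2)cc1)[C@@H](c1cc(OCc2ccccc2)cc(OCc2ccccc2)c1)c1c(O[Si](C)(C)C(C)(C)C)cc(Br)cc1OCc1ccccc1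
F4 | step 10 | (1R,2S)-2-[2-(benzyloxy)-4-bromo-6-hydroxyphenyl]-1-[4-(benzyloxy)phenyl]-2-[3,5-bis(benzyloxy)phenyl]ethan-1-ol | O[C@@H](c1ccc(OCc2ccccc2)cc1)[C@@H](c1cc(OCc2ccccc2)cc(OCc2ccccc2)c1)c1c(O)cc(Br)cc1OCc1ccccc1
F5 | step 24 | (2S,3S)-6-bromo-3-[(2S,3S)-3-(3,5-dihydroxyphenyl)-4-hydroxy-2-(4-hydroxyphenyl)-2,3-dihydro-1-benzofuran-6-yl]-2-(4-hydroxyphenyl)-2,3-dihydro-1-benzofuran-4-ol | Brc1cc(O)c2c(c1)O[C@H](c1ccc(O)cc1)[C@H]2c1cc(O)c2c(c1)O[C@H](c1ccc(O)cc1)[C@H]2c1cc(O)cc(O)c1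
F6 | step 24 | hexaacetate of F5 | Brc1cc(OC(C)=O)c2c(c1)O[C@H](c1ccc(OC(C)=O)cc1)[C@H]2c1cc(OC(C)=O)c2c(c1)O[C@H](c1ccc(OC(C)=O)cc1)[C@H]2c1cc(OC(C)=O)cc(OC(C)=O)c1
F7 | step 24 | 4-ethenylbenzene-1,3-diol | C=Cc1ccc(O)cc1O
F8 | step 24 | 4-ethenyl-1,3-phenylene diacetate | C=Cc1ccc(OC(C)=O)cc1OC(C)=O
F9 | step 24 | octaacetate of the target | CC(=O)Oc1ccc(/C=C/c2cc(OC(C)=O)c3c(c2)O[C@H](c2ccc(OC(C)=O)cc2)[C@H]3c2cc(OC(C)=O)c3c(c2)O[C@H](c2ccc(OC(C)=O)cc2)[C@H]3c2cc(OC(C)=O)cc(OC(C)=O)c2)c(OC(C)=O)c1
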